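You take the reading at 25 min. The exchanges among intermediate A, intermediate B and target relax, each by its own step alone, with half-lives of 0.149 min, 0.411 min and 0.412 min, short against that time, so I reckon with end states, not curves.

solid substrate 1.2 M; reagent 1.14 M (in portions, 3); time 25 min; the portions of reagent follow each other after 3.0 s, the first at the start

    intermediate B ⇌ target (K1 = 1.8, k1 = 0.050 s⁻¹)
    target ⇌ intermediate A (K2 = 0.86, k2 = 0.013 s⁻¹)
    starting material + reagent → intermediate A (k3 = 0.10 M⁻¹ s⁻¹)
    intermediate A ⇌ intermediate B (k4 = 0.011 s⁻¹)
    starting material + reagent → intermediate B (k5 = 0.17 M⁻¹ s⁻¹)
    solid substrate ⇌ starting material, rate k6*(cs6 - [starting material]) while solid is left; crystals form when [starting material] > cs6 (cs6 = 0.62 M, k6 = 0.046 s⁻¹)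

- given per volume of solution although it is solid: solid substrate
- at the start none of the solid substrate is in solution
- what has only dissolved of solid substrate counts as not reacted
- the reaction counts as stopped when no species that holds the solid substrate changes by six tenths of a point or more over the second half of the time
- run time (flask): 25 min

- which holds at 25 min: what has brought the reaction to rest, or that it has not come to rest (for what has run out or reacted, a solid counts together with what of it has only dissolved) (forward and back rates have come level / the reagent has run out first / all of the solid substrate has reacted / it is still moving)
- part of the solid substrate that has turned into other species by 25 min (what has only dissolved does not count)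
- target at 25 min, in percent of the solid substrate charged
- intermediate A at 25 min, in percent of the solid substrate charged

Each coupling step takes one starting material and one reagent and puts one molecule into the pool of intermediate A, intermediate B and target. In this flask the reagent is the limiting reagent, so I expect it to run out first, with a pool of 1.14 M and a conversion of 95.0 %.

At equilibrium I reckon the pool as [intermediate B] : [target] : [intermediate A] = 1 : 1.8 : 1.55, which is thermodynamic control of the split. I carry the equilibrium share of target in the pool, its term in that ratio over the sum: 41.4 %. For intermediate A the share is 35.6 %. Conversion times share gives target 39.3 % and intermediate A 33.8 %.

The forecast says the reagent has run out first, with conversion 95 %, target 39.3 % and intermediate A 33.8 %, and gives as one of its grounds: “The A, B and target cycle relaxes in a few minutes”.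

The simulation of this flask reports that the reagent has run out first, with 0 % of it left, conversion 95.0 %, target 39.3 % and intermediate A 33.8 %. Target already stands at 39.3 % at 12.5 min and is 39.3 % at 25.0 min. Target over conversion is 41.4 %, against the share of 41.4 %. The short way is one minimum and one ratio, and in this flask the drawn-out feeding of reagent makes no difference to conversion.

Now take the neighbouring flask with 0.48 M of solid substrate, the reagent and the time as before. There the solid substrate is the smaller charge, so the pool is 0.480 M, conversion is 100 %, and the same shares give target 41.4 % and intermediate A 35.6 %, with 57.9 % of the reagent over. The simulation of that neighbour gives conversion 100 %, target 41.4 %, intermediate A 35.6 %, and 58 % of its reagent left.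

The constants are made up; what happens was integrated by code.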